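**Strategy.** The synthesis rests on reading the trimethylcyclohexene ring of the β half (C1–C6) as the electrocyclisation product of an acyclic trienoate: the tetrasubstituted C5=C6 olefin flanked by the quaternary carbon C1 is exactly what a 1,1-dimethylhexatriene gives. A Wittig union of two C5 isoprenoid pieces creates C3=C4, and in the same pot the (4Z)-triene closes C1–C6 to ethyl safranate. Asymmetric hydroboration of the residual C3=C4 olefin then installs the ring's only stereocentre. A carbonylative Stille coupling supplies the C8 ketone with the C9 hydroxymethyl-vinyl unit, and two further Wittig reactions with a C10 dialdehyde and an ε-ring C15 salt from (R)-α-ionone complete the polyene.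

Key step: step 1

Remark: (R)-α-ionone of high enantiomeric purity is taken as a purchased material; atoms are named by carotenoid numbering (C1–C6 for the ring of the β half, primed numbers for the ε half).

**Step 1**
Reactants: 1 (3-methylbut-2-en-1-yl)triphenylphosphonium bromide; 2 ethyl (E)-3-methyl-4-oxobut-2-enoate
Product: 7 ethyl 2,6,6-trimethylcyclohexa-1,3-diene-1-carboxylate (ethyl safranate), via ylide 3 (not isolated), via (2E,4E)-trienoate 4 (not isolated), via (2E,4Z)-trienoate 5 (not isolated), via ethyl α-safranate 6 (not isolated)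
Conditions: NaN(SiMe3)2, THF, −78 → 0 °C; solvent change to o-xylene, I2 (3 mol%), 140 °C; then DBU (0.2 equiv), 80 °C
Reagents that add atoms: none
Why: The semi-stabilised allylic ylide 3 should condense with the aldehyde carbon of 2 (Wittig olefination) to give the trienoate as a 4E/4Z mixture with the 2E geometry of 2 retained, and iodine equilibrates 4 and 5 at 140 °C. Only 5 can reach the s-cis,s-cis conformation, and its thermal disrotatory 6π-electrocyclisation closes the six-membered carbocycle between C1 and C6 irreversibly, so the whole mixture should drain through 5. The closest known reactions are the Wittig couplings of ethyl 3-formylcrotonate in retinoid synthesis and the thermal cyclisation of 1,1-dimethyl-substituted (Z)-hexatrienes such as alloocimene to pyronenes. The only new stereocentre, C6 of 6, is formed racemic and is erased when DBU moves the C6 hydrogen to C2 and brings the diene into conjugation with the ester. The step needs ring closure to win over the reversible [1,7]-hydrogen shift from the inward C1 methyl; the ester sits outward (2E) and keeps the trienoate conjugated, so the shifted triene should stay a minor, reverting component.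

**Step 2**
Reactants: 7 ethyl safranate
Product: 8 (2,6,6-trimethylcyclohexa-1,3-dien-1-yl)methanol (safranol)
Conditions: i-Bu2AlH (2.2 equiv), CH2Cl2, −78 → 0 °C; Rochelle salt work-up
Reagents that add atoms: none
Why: Hydride reduction of the hindered conjugated ester should stop cleanly at the dienyl carbinol, since the aluminium hydride does not touch the diene.

**Step 3**
Reactants: 8 safranol
Product: 9 1-{[(2-methoxypropan-2-yl)oxy]methyl}-2,6,6-trimethylcyclohexa-1,3-diene
Conditions: 2-methoxypropene, PPTS (cat.), CH2Cl2, 0 °C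
Reagents that add atoms: 2-methoxypropene, COC(C)=C
Why: Acid-catalysed acetal formation masks the allylic hydroxyl so that it does not consume the borane in the next step, and the mixed acetal is stable to the basic peroxide work-up.

**Step 4**
Reactants: 9 safranol 2-methoxyprop-2-yl ether
Product: 12 (1R)-4-(hydroxymethyl)-3,5,5-trimethylcyclohex-3-en-1-ol, via organoborane 10 (not isolated), via acetal alcohol 11 (not isolated)
Conditions: pre-formed (+)-Ipc2BH (from (−)-α-pinene), THF, −25 °C, 48 h; NaOH, H2O2, 0 → 25 °C; then AcOH/THF/H2O, 25 °C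
Reagents that add atoms: hydrogen peroxide, OO
Why: In this asymmetric hydroboration–oxidation the bulky dialkylborane should add only to the cis-disubstituted C3=C4 olefin with boron at C3 (the diene terminus remote from the fully substituted C5, the developing positive charge at C4 being stabilised by C5=C6), the reagent from (−)-α-pinene selecting the face that gives 3R (the mirror-image sense of the cis-2-butene to (R)-2-butanol case with the antipodal reagent, once the changed priorities are allowed for); oxidation retains configuration and mild acid removes the acetal.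

**Step 5**
Reactants: 12 (1R)-4-(hydroxymethyl)-3,5,5-trimethylcyclohex-3-en-1-ol
Product: 13 (1R)-4-(chloromethyl)-3,5,5-trimethylcyclohex-3-en-1-ol
Conditions: NCS, Me2S, CH2Cl2, −20 → 0 °C
Reagents that add atoms: N-chlorosuccinimide, O=C1CCC(=O)N1Cl
Why: Corey–Kim chlorination displaces only the primary allylic alkoxysulfonium group, so the secondary C3 hydroxyl and its configuration should be untouched.

**Step 6**
Reactants: 14 tert-butyldimethyl(prop-2-yn-1-yloxy)silane
Product: 16 methyl 4-{[tert-butyl(dimethyl)silyl]oxy}but-2-ynoate, via lithium acetylide 15 (not isolated)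
Conditions: n-BuLi, THF, −78 °C; ClCO2Me, −78 → 0 °C
Reagents that add atoms: methyl chloroformate, COC(=O)Cl
Why: Acylation of a lithium acetylide with a chloroformate is a standard route to ynoates and supplies the carbon that becomes C11.

**Step 7**
Reactants: 16 methyl 4-{[tert-butyl(dimethyl)silyl]oxy}but-2-ynoate
Product: 18 methyl (2E)-4-{[tert-butyl(dimethyl)silyl]oxy}-3-(tributylstannyl)but-2-enoate, via vinylcopper adduct 17 (not isolated)
Conditions: Bu3SnH, LiN(i-Pr)2, THF, −40 °C; CuBr·SMe2, −78 °C; then 16 and MeOH (2 equiv), −78 °C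
Reagents that add atoms: tributyltin hydride, CCCC[SnH](CCCC)CCCC
Why: Stannylcupration of an ynoate is a syn addition with tin at the β-carbon, and protonation of the vinylcopper at −78 °C by the methanol present traps the kinetic adduct, so tin and hydrogen end cis and the silyloxymethyl carbon (C19) lies cis to the ester carbon (C11).

**Step 8**
Reactants: 18 stannyl enoate
Product: 19 (2E)-4-{[tert-butyl(dimethyl)silyl]oxy}-3-(tributylstannyl)but-2-en-1-ol
Conditions: i-Bu2AlH (2.2 equiv), CH2Cl2, −78 °C
Reagents that add atoms: none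
Why: 1,2-Reduction of the enoate should give the allylic alcohol without touching the vinylstannane or the silyl ether, leaving C11 free and C19 protected.

**Step 9**
Reactants: 13 allylic chloride; 19 vinylstannane
Product: 20 (3E)-3-({[tert-butyl(dimethyl)silyl]oxy}methyl)-5-hydroxy-1-[(4R)-4-hydroxy-2,6,6-trimethylcyclohex-1-en-1-yl]pent-3-en-2-one
Conditions: Pd2(dba)3 (2.5 mol%), AsPh3 (20 mol%), CO (3 atm), THF, 50 °C
Reagents that add atoms: carbon monoxide, [C-]#[O+]
Why: In this carbonylative Stille coupling, oxidative addition of the allylic chloride, CO insertion at the unhindered C7 terminus of the allylpalladium species and transmetallation with the vinylstannane should give the β,γ-unsaturated ketone, with tin replaced by the acyl group with retention of the C9=C10 geometry.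

**Step 10**
Reactants: 20 hydroxy enone
Product: 22 [(2E)-3-({[tert-butyl(dimethyl)silyl]oxy}methyl)-5-[(4R)-4-hydroxy-2,6,6-trimethylcyclohex-1-en-1-yl]-4-oxopent-2-en-1-yl]triphenylphosphonium bromide, via allylic bromide 21 (not isolated)
Conditions: NBS, Me2S, CH2Cl2, −30 → 0 °C; then PPh3, 25 °C
Reagents that add atoms: N-bromosuccinimide, O=C1CCC(=O)N1Br; triphenylphosphine, c1ccc(cc1)P(c1ccccc1)c1ccccc1
Why: Corey–Kim-type bromination converts only the primary allylic alcohol (the secondary C3 hydroxyl is not displaced), and the reactive γ-bromo enone is quaternised by PPh3 in the same pot.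

**Step 11**
Reactants: 23 (R)-α-ionone
Product: 24 ethyl (2E,4E)-3-methyl-5-[(1R)-2,6,6-trimethylcyclohex-2-en-1-yl]penta-2,4-dienoate
Conditions: triethyl phosphonoacetate, NaH, THF, 0 → 65 °C; the minor 2Z isomer removed by chromatography
Reagents that add atoms: triethyl phosphonoacetate, CCOC(=O)CP(=O)(OCC)OCC
Why: Horner–Wadsworth–Emmons olefination of the methyl ketone should give mainly the 2E dienoate, and the weakly basic phosphonate anion does not deprotonate the C6′ hydrogen, so its configuration is kept.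

**Step 12**
Reactants: 24 dienoate
Product: 25 ethyl (2E,4E)-3-methyl-5-[(1R)-2,6,6-trimethyl-4-oxocyclohex-2-en-1-yl]penta-2,4-dienoate
Conditions: t-BuOOH, Rh2(cap)4 (1 mol%), K2CO3, CH2Cl2, 25 °C
Reagents that add atoms: tert-butyl hydroperoxide, CC(C)(C)OO
Why: Allylic oxidation of the ring methylene next to C4′=C5′ to the enone is the known mode for α-ionylidene esters; the side-chain diene is deactivated by the ester.

**Step 13**
Reactants: 25 oxo ester
Product: 26 ethyl (2E,4E)-5-[(1R,4R)-4-hydroxy-2,6,6-trimethylcyclohex-2-en-1-yl]-3-methylpenta-2,4-dienoate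
Conditions: (S)-Me-CBS oxazaborolidine (0.2 equiv), catecholborane, toluene, −78 °C; the 3′-epimer removed by chromatography
Reagents that add atoms: none
Why: In this Corey–Bakshi–Shibata reduction the olefinic side of the enone acts as the large group, so the (S)-catalyst should deliver hydride to give the 3′R carbinol (trans to the C6′ side chain) under reagent control; the minor epimer is a separable diastereomer.

**Step 14**
Reactants: 26 hydroxy ester
Product: 27 (2E,4E)-5-[(1R,4R)-4-hydroxy-2,6,6-trimethylcyclohex-2-en-1-yl]-3-methylpenta-2,4-dien-1-ol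
Conditions: i-Bu2AlH (3.5 equiv), CH2Cl2, −78 °C
Reagents that add atoms: none
Why: 1,2-Reduction of the dienoate gives the primary dienyl alcohol; the free secondary hydroxyl only consumes one equivalent of hydride.

**Step 15**
Reactants: 27 diol
Product: 28 [(2E,4E)-5-[(1R,4R)-4-hydroxy-2,6,6-trimethylcyclohex-2-en-1-yl]-3-methylpenta-2,4-dien-1-yl]triphenylphosphonium bromide
Conditions: PPh3·HBr, MeOH, 0 → 25 °C
Reagents that add atoms: triphenylphosphine hydrobromide, [Br-].c1ccc(cc1)[PH+](c1ccccc1)c1ccccc1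
Why: The primary dienyl alcohol ionises to the same pentadienyl cation as in the classical vinyl-ionol route and is trapped by phosphine at the primary terminus; low temperature spares the ring allylic hydroxyl.

**Step 16**
Reactants: 28 ε C15 phosphonium bromide; 29 (2E,4E,6E)-2,7-dimethylocta-2,4,6-trienedial (2.5 equiv)
Product: 31 (3R,6R)-3-hydroxy-12′-apo-ε-caroten-12′-al, via ylide 30 (not isolated)
Conditions: NaOMe, MeOH/CH2Cl2, −10 → 25 °C; then reflux in heptane (Z → E)
Reagents that add atoms: none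
Why: Wittig mono-olefination of the symmetrical dialdehyde used in excess is the standard C15 + C10 carotenoid coupling; the free hydroxyl is tolerated and the new C11′=C12′ bond is equilibrated thermally to E.

**Step 17**
Reactants: 22 β C15 phosphonium bromide; 31 C25 aldehyde
Product: 33 (3R,3′R,6′R)-19-{[tert-butyl(dimethyl)silyl]oxy}-3,3′-dihydroxy-7,8-dihydro-β,ε-caroten-8-one, via ylide 32 (not isolated)
Conditions: NaOMe (1.2 equiv), MeOH/CH2Cl2, 0 → 25 °C; then reflux in heptane (Z → E)
Reagents that add atoms: none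
Why: The ylide is stabilised through C9=C10 by the C8 ketone, so it forms in preference to the C7 enolate and should add to the polyenal to give the E C11=C12 bond (Wittig olefination); the C19 silyl ether prevents hemiacetal or furan formation.

**Step 18**
Reactants: 33 silyl ether
Product: 34 (3R,3′R,6′R)-3,19,3′-trihydroxy-7,8-dihydro-β,ε-caroten-8-one (target, CNP0183826.2)
Conditions: Bu4NF, AcOH (1:1), THF, 0 → 25 °C, dark, argon
Reagents that add atoms: none
Why: Buffered fluoride cleaves the primary allylic silyl ether without acid that would ionise the allylic C3′ hydroxyl and without base strong enough to move C5=C6 into conjugation with the ketone.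

**Compound list**
1 | (3-methylbut-2-en-1-yl)triphenylphosphonium bromide | [Br-].CC(C)=CC[P+](c1ccccc1)(c1ccccc1)c1ccccc1 | starting material
2 | ethyl (E)-3-methyl-4-oxobut-2-enoate | CCOC(=O)/C=C(\C)C=O | starting material
3 | (3-methylbut-2-en-1-ylidene)triphenylphosphorane | CC(C)=CC=P(c1ccccc1)(c1ccccc1)c1ccccc1 | intermediate
4 | ethyl (2E,4E)-3,7-dimethylocta-2,4,6-trienoate | CCOC(=O)/C=C(C)/C=C/C=C(C)C | intermediate
5 | ethyl (2E,4Z)-3,7-dimethylocta-2,4,6-trienoate | CCOC(=O)/C=C(C)/C=C\C=C(C)C | intermediate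
6 | ethyl 2,6,6-trimethylcyclohexa-2,4-diene-1-carboxylate (racemic) | CCOC(=O)C1C(C)=CC=CC1(C)C | intermediate
7 | ethyl 2,6,6-trimethylcyclohexa-1,3-diene-1-carboxylate | CCOC(=O)C1=C(C)C=CCC1(C)C | intermediate
8 | (2,6,6-trimethylcyclohexa-1,3-dien-1-yl)methanol | OCC1=C(C)C=CCC1(C)C | intermediate
9 | 1-{[(2-methoxypropan-2-yl)oxy]methyl}-2,6,6-trimethylcyclohexa-1,3-diene | COC(C)(C)OCC1=C(C)C=CCC1(C)C | intermediate
10 | B-alkyl-diisopinocampheylborane, boron on C3 on the face of the later hydroxyl | COC(C)(C)OCC1=C(C)C[C@@H](B([C@H]2C[C@H]3C[C@@H]([C@@H]2C)C3(C)C)[C@H]2C[C@H]3C[C@@H]([C@@H]2C)C3(C)C)CC1(C)C | intermediate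
11 | (1R)-4-{[(2-methoxypropan-2-yl)oxy]methyl}-3,5,5-trimethylcyclohex-3-en-1-ol | COC(C)(C)OCC1=C(C)C[C@@H](O)CC1(C)C | intermediate
12 | (1R)-4-(hydroxymethyl)-3,5,5-trimethylcyclohex-3-en-1-ol | OCC1=C(C)C[C@@H](O)CC1(C)C | intermediate
13 | (1R)-4-(chloromethyl)-3,5,5-trimethylcyclohex-3-en-1-ol | ClCC1=C(C)C[C@@H](O)CC1(C)C | intermediate
14 | tert-butyldimethyl(prop-2-yn-1-yloxy)silane | C#CCO[Si](C)(C)C(C)(C)C | starting material
15 | lithium acetylide of 14 | [Li]C#CCO[Si](C)(C)C(C)(C)C | intermediate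
16 | methyl 4-{[tert-butyl(dimethyl)silyl]oxy}but-2-ynoate | COC(=O)C#CCO[Si](C)(C)C(C)(C)C | intermediate
17 | vinylcopper adduct, copper cis to tin | COC(=O)/C([Cu])=C(\CO[Si](C)(C)C(C)(C)C)[Sn](CCCC)(CCCC)CCCC | intermediate
18 | methyl (2E)-4-{[tert-butyl(dimethyl)silyl]oxy}-3-(tributylstannyl)but-2-enoate | COC(=O)/C=C(\CO[Si](C)(C)C(C)(C)C)[Sn](CCCC)(CCCC)CCCC | intermediate
19 | (2E)-4-{[tert-butyl(dimethyl)silyl]oxy}-3-(tributylstannyl)but-2-en-1-ol | OC/C=C(\CO[Si](C)(C)C(C)(C)C)[Sn](CCCC)(CCCC)CCCC | intermediate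
20 | (3E)-3-({[tert-butyl(dimethyl)silyl]oxy}methyl)-5-hydroxy-1-[(4R)-4-hydroxy-2,6,6-trimethylcyclohex-1-en-1-yl]pent-3-en-2-one | OC/C=C(\CO[Si](C)(C)C(C)(C)C)C(=O)CC1=C(C)C[C@@H](O)CC1(C)C | intermediate
21 | (3E)-5-bromo-3-({[tert-butyl(dimethyl)silyl]oxy}methyl)-1-[(4R)-4-hydroxy-2,6,6-trimethylcyclohex-1-en-1-yl]pent-3-en-2-one | BrC/C=C(\CO[Si](C)(C)C(C)(C)C)C(=O)CC1=C(C)C[C@@H](O)CC1(C)C | intermediate
22 | [(2E)-3-({[tert-butyl(dimethyl)silyl]oxy}methyl)-5-[(4R)-4-hydroxy-2,6,6-trimethylcyclohex-1-en-1-yl]-4-oxopent-2-en-1-yl]triphenylphosphonium bromide | [Br-].O=C(CC1=C(C)C[C@@H](O)CC1(C)C)/C(CO[Si](C)(C)C(C)(C)C)=C/C[P+](c1ccccc1)(c1ccccc1)c1ccccc1 | intermediate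
23 | (R)-α-ionone | CC1=CCCC(C)(C)[C@H]1/C=C/C(C)=O | starting material
24 | ethyl (2E,4E)-3-methyl-5-[(1R)-2,6,6-trimethylcyclohex-2-en-1-yl]penta-2,4-dienoate | CC1=CCCC(C)(C)[C@H]1/C=C/C(C)=C/C(=O)OCC | intermediate
25 | ethyl (2E,4E)-3-methyl-5-[(1R)-2,6,6-trimethyl-4-oxocyclohex-2-en-1-yl]penta-2,4-dienoate | CC1=CC(=O)CC(C)(C)[C@H]1/C=C/C(C)=C/C(=O)OCC | intermediate
26 | ethyl (2E,4E)-5-[(1R,4R)-4-hydroxy-2,6,6-trimethylcyclohex-2-en-1-yl]-3-methylpenta-2,4-dienoate | CC1=C[C@H](O)CC(C)(C)[C@H]1/C=C/C(C)=C/C(=O)OCC | intermediate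
27 | (2E,4E)-5-[(1R,4R)-4-hydroxy-2,6,6-trimethylcyclohex-2-en-1-yl]-3-methylpenta-2,4-dien-1-ol | CC1=C[C@H](O)CC(C)(C)[C@H]1/C=C/C(C)=C/CO | intermediate
28 | [(2E,4E)-5-[(1R,4R)-4-hydroxy-2,6,6-trimethylcyclohex-2-en-1-yl]-3-methylpenta-2,4-dien-1-yl]triphenylphosphonium bromide | [Br-].CC1=C[C@H](O)CC(C)(C)[C@H]1/C=C/C(C)=C/C[P+](c1ccccc1)(c1ccccc1)c1ccccc1 | intermediate
29 | (2E,4E,6E)-2,7-dimethylocta-2,4,6-trienedial | O=C/C(C)=C/C=C/C=C(C)/C=O | starting material
30 | ylide of 28 | CC1=C[C@H](O)CC(C)(C)[C@H]1/C=C/C(C)=C/C=P(c1ccccc1)(c1ccccc1)c1ccccc1 | intermediate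
31 | (3R,6R)-3-hydroxy-12′-apo-ε-caroten-12′-al (all-E) | CC1=C[C@H](O)CC(C)(C)[C@H]1/C=C/C(C)=C/C=C/C(C)=C/C=C/C=C(C)/C=O | intermediate
32 | ylide of 22 | O=C(CC1=C(C)C[C@@H](O)CC1(C)C)/C(CO[Si](C)(C)C(C)(C)C)=C/C=P(c1ccccc1)(c1ccccc1)c1ccccc1 | intermediate
33 | (3R,3′R,6′R)-19-{[tert-butyl(dimethyl)silyl]oxy}-3,3′-dihydroxy-7,8-dihydro-β,ε-caroten-8-one | CC1=C[C@H](O)CC(C)(C)[C@H]1/C=C/C(C)=C/C=C/C(C)=C/C=C/C=C(C)/C=C/C=C(\CO[Si](C)(C)C(C)(C)C)C(=O)CC1=C(C)C[C@@H](O)CC1(C)C | intermediate
34 | (3R,3′R,6′R)-3,19,3′-trihydroxy-7,8-dihydro-β,ε-caroten-8-one | CC1=C[C@H](O)CC(C)(C)[C@H]1/C=C/C(C)=C/C=C/C(C)=C/C=C/C=C(C)/C=C/C=C(\CO)C(=O)CC1=C(C)C[C@@H](O)CC1(C)C | target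

**Totals.** 18 steps in all. The longest linear sequence is 9 steps (1, 2, 3, 4, 5, 9, 10, 17, 18).

**Steps most likely to fail**

Step 1. The iodine-mediated 4E → 4Z equilibration may be slow against polymerisation at 140 °C, and the [1,7]-hydrogen shift of the (4Z)-triene may divert material into a regioisomeric ring closure. Fallback, setting out from 2 and returning at 7: Ohira–Bestmann alkynylation of 2 (dimethyl (1-diazo-2-oxopropyl)phosphonate, K2CO3, EtOH) gives ethyl (E)-3-methylpent-2-en-4-ynoate F1. Sonogashira coupling of F1 with 1-bromo-2-methylprop-1-ene (Pd(PPh3)2Cl2, CuI, Et3N) gives ethyl (E)-3,7-dimethylocta-2,6-dien-4-ynoate F2. Semi-hydrogenation over Pd/CaCO3 poisoned with Pb(OAc)2 and quinoline then delivers 5 with the 4Z geometry fixed by synthesis. This closes to 6 near 100 °C without iodine and is isomerised by DBU to 7.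

Step 4. Boron may add at C4 instead of C3 (giving the allylic 4-ol), or the facial selectivity of the hindered diene may be poor. Fallback, setting out from 9 and returning at 12: Jacobsen epoxidation of the cis-disubstituted C3=C4 olefin (the (salen)MnCl enantiomer that gives the 3S,4R oxide, NaOCl, 4-phenylpyridine N-oxide) gives (1R,6S)-3-{[(2-methoxypropan-2-yl)oxy]methyl}-2,4,4-trimethyl-7-oxabicyclo[4.1.0]hept-2-ene F3. Palladium-catalysed formate hydrogenolysis (Pd2(dba)3, PBu3, HCO2H/Et3N, dioxane) delivers hydride to allylic C4 and leaves the C3 oxygen in place, giving 11. AcOH/THF/H2O then gives 12.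

Step 9. Slow transmetallation of the α-substituted vinylstannane may let direct (CO-free) allyl–vinyl coupling or migration of C5=C6 into conjugation compete. Fallback, setting out from 13 and returning at 20: palladium-catalysed methoxycarbonylation (Pd(OAc)2, PPh3, CO, MeOH, Et3N) gives methyl [(4R)-4-hydroxy-2,6,6-trimethylcyclohex-1-en-1-yl]acetate F4. Acylation of lithiated dimethyl [2-(tert-butyldimethylsilyloxy)ethyl]phosphonate (LiN(i-Pr)2, 3 equiv, THF, −78 °C) with F4 gives the β-ketophosphonate dimethyl {1-[(tert-butyldimethylsilyl)oxy]-4-[(4R)-4-hydroxy-2,6,6-trimethylcyclohex-1-en-1-yl]-3-oxobutan-2-yl}phosphonate F5. Horner–Wadsworth–Emmons reaction of F5 with glycolaldehyde (Ba(OH)2, wet THF) should give 20 with the E geometry.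

**Further compounds**
F1 | step 1 | ethyl (E)-3-methylpent-2-en-4-ynoate | CCOC(=O)/C=C(\C)C#C
F2 | step 1 | ethyl (E)-3,7-dimethylocta-2,6-dien-4-ynoate | CCOC(=O)/C=C(\C)C#CC=C(C)C
F3 | step 4 | (1R,6S)-3-{[(2-methoxypropan-2-yl)oxy]methyl}-2,4,4-trimethyl-7-oxabicyclo[4.1.0]hept-2-ene | COC(C)(C)OCC1=C(C)[C@H]2O[C@H]2CC1(C)C
F4 | step 9 | methyl [(4R)-4-hydroxy-2,6,6-trimethylcyclohex-1-en-1-yl]acetate | COC(=O)CC1=C(C)C[C@@H](O)CC1(C)C
F5 | step 9 | dimethyl {1-[(tert-butyldimethylsilyl)oxy]-4-[(4R)-4-hydroxy-2,6,6-trimethylcyclohex-1-en-1-yl]-3-oxobutan-2-yl}phosphonate | COP(=O)(OC)C(CO[Si](C)(C)C(C)(C)C)C(=O)CC1=C(C)C[C@@H](O)CC1(C)C
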